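**Plan**
- Retrosynthesis: cut the three aryl O–Si bonds, then the side-chain CH=CH bond (cross-metathesis), then the Cα–Cβ bond of the three-carbon linker on C5 (aldol condensation, conjugate reduction), then the C3=C4 unsaturation, and last the C4a–C5 and C6–C7 bonds of the benzene ring.
- The last cut is possible because the chromene benzene ring has four adjacent substituted carbons (C4a, C5, C8, C8a) and its two oxygens sit on the neighbours C8 and C8a. C7–C8–C8a–C4a is therefore a 2,3-dioxygenated diene whose C4a=C8a bond is the enol ether of a dihydropyran that already holds O1 and C2.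
- Forward: the pyran ring is made first (δ-lactone, then 6-acetyl-dihydropyran and its silyl dienol ether). The benzene ring is closed on it by [4+2] addition of methyl propiolate and aromatised. The heterocycle is dehydrogenated to the 2H-chromene, then the linker and finally the side chain are attached.
- Stereochemistry: the only stereocentre, quaternary C2, is set in step 1 by enantioselective allylboration of methyl 5-oxohexanoate and is not touched afterwards. The E side-chain alkene comes from cross-metathesis.

Key step: step 6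

Assumption: the iPr-DuPHOS used is the ligand antipode that sends the allyl group to the Re face of the methyl ketone; the sense of induction is to be established in a trial.

Note: atom labels (O1, C2 … C8a) are those of the final chromene and are used for all intermediates. The C2 descriptor changes from S to R at the chroman-to-chromene step only because C3 becomes sp2 and then outranks the allyl carbon; no bond at C2 is made or broken.

Step 1
Reactants: 1 methyl 5-oxohexanoate; 2 allylboronic acid pinacol ester
Product: 4 (6S)-6-allyl-6-methyloxan-2-one, via methyl (5S)-5-hydroxy-5-methyloct-7-enoate 3 (not isolated)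
Conditions: CuF2·2H2O (3 mol %), iPr-DuPHOS (6 mol %, antipode that gives the (5S) alcohol 3), La(OiPr)3 (4.5 mol %), DMF, −40 °C; aq NH4Cl; then TsOH·H2O (5 mol %), CH2Cl2, 20 °C
Reagents that add atoms: none
Why: Copper-catalysed enantioselective allylboration of a ketone (boron-to-copper transmetalation gives a chiral bisphosphine allylcopper that adds through a cyclic transition state, La(OiPr)3 speeding turnover), in which the ligand distinguishes methyl from the ester-bearing chain and delivers allyl to the Re face to set C2 as S, after which the δ-hydroxy ester closes to the six-membered lactone under acid; the enantiomeric purity of 4 is to be assayed before going on.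

Step 2
Reactants: 4 (6S)-6-allyl-6-methyloxan-2-one
Product: 5 (6S)-6-allyl-6-methyloxan-2-ol (anomer mixture)
Conditions: iBu2AlH (1.1 equiv), CH2Cl2, −78 °C; Rochelle salt work-up
Reagents that add atoms: none
Why: Partial reduction of a δ-lactone with iBu2AlH at low temperature stops at the tetrahedral aluminate, which gives the cyclic hemiacetal on work-up, while the alkene and C2 are not involved.

Step 3
Reactants: 5 (6S)-6-allyl-6-methyloxan-2-ol
Product: 7 (2S)-2-allyl-2-methyl-3,4-dihydro-2H-pyran, via anomeric mesylate 6 (not isolated)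
Conditions: MsCl (1.5 equiv), Et3N (4 equiv), THF, 0 → 65 °C; product kept in solution (volatile, acid-sensitive)
Reagents that add atoms: none
Why: Lactol dehydration through the anomeric mesylate, which ionises to the oxocarbenium ion and loses a proton from the neighbouring ring CH2 to Et3N (the usual lactol-to-cyclic-enol-ether elimination), the quaternary C2 leaving no other direction of elimination.

Step 4
Reactants: 7 (2S)-2-allyl-2-methyl-3,4-dihydro-2H-pyran; 8 N-methoxy-N-methylacetamide
Product: 10 1-[(2S)-2-allyl-2-methyl-3,4-dihydro-2H-pyran-6-yl]ethan-1-one, via 6-lithio dihydropyran 9 (not isolated)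
Conditions: t-BuLi (1.3 equiv), THF/pentane, −78 → 0 °C; then 8, −78 °C; H2O quench
Reagents that add atoms: none
Why: Oxygen-directed α-lithiation of a cyclic enol ether with t-BuLi (as for 3,4-dihydro-2H-pyran itself) followed by acylation with a Weinreb amide, whose chelated tetrahedral adduct prevents a second addition and releases the methyl ketone only on quench.

Step 5
Reactants: 10 1-[(2S)-2-allyl-2-methyl-3,4-dihydro-2H-pyran-6-yl]ethan-1-one
Product: 11 tert-butyl({1-[(2S)-2-allyl-2-methyl-3,4-dihydro-2H-pyran-6-yl]ethenyl}oxy)dimethylsilane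
Conditions: TBSOTf (1.2 equiv), Et3N (2 equiv), CH2Cl2, 0 °C; non-acidic work-up, used crude
Reagents that add atoms: tert-butyldimethylsilyl trifluoromethanesulfonate, CC(C)(C)[Si](C)(C)OS(=O)(=O)C(F)(F)F
Why: Soft enolisation of a methyl ketone (silyl triflate activation, then Et3N removes one of the only α-hydrogens, those of CH3) gives the cross-conjugated 2-silyloxy diene, the kinetically slower γ-deprotonation at ring C4 being avoided at 0 °C.

Step 6
Reactants: 11 tert-butyl({1-[(2S)-2-allyl-2-methyl-3,4-dihydro-2H-pyran-6-yl]ethenyl}oxy)dimethylsilane; 12 methyl propiolate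
Product: 14 methyl (2S)-2-allyl-8-(tert-butyldimethylsilyloxy)-2-methylchromane-5-carboxylate, via cyclohexadiene cycloadduct 13 (not isolated)
Conditions: 12 (3 equiv), toluene, 100 °C, sealed tube; cool to 20 °C; DDQ (1.1 equiv), toluene, 20 °C
Reagents that add atoms: none
Why: The electron-rich diene C7=C8–C8a=C4a, its HOMO raised by the C8 silyloxy group and by O1, adds the electron-poor alkyne in a concerted, asynchronous normal-demand [4+2] cycloaddition in which the C6–C7 bond runs ahead of the C4a–C5 bond. The closest known reaction type is the Diels–Alder reaction of 2-silyloxy and 2,3-dioxygenated 1,3-dienes with alkynoates followed by quinone dehydrogenation to catechol ethers. The six-membered carbocycle closes by suprafacial [4π+2π] addition across the diene termini C7 and C4a, an s-cis geometry the semicyclic diene reaches easily because C4 is the outside substituent on C4a. No lasting stereocentre is formed, since C4a of cyclohexadiene 13 arises as an epimer mixture and becomes aromatic, and the remote quaternary C2 is untouched. The step needs the ester-bearing alkyne carbon to bond to C4a: the silyloxy group on C8 and the alkyl substituent on C4a both make the unhindered CH2 terminus C7 the nucleophilic end that attacks the β-carbon of the propiolate, and together they must outweigh the opposite push of O1, while the isolated allyl alkene is too unreactive to compete. DDQ then removes the doubly allylic hydrogens at C7 and C4a at room temperature, driven by aromatisation, and leaves the C8 silyl ether and the chroman CH2 groups intact.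

Step 7
Reactants: 14 methyl (2S)-2-allyl-8-(tert-butyldimethylsilyloxy)-2-methylchromane-5-carboxylate
Product: 15 methyl (2R)-2-allyl-8-(tert-butyldimethylsilyloxy)-2-methyl-2H-chromene-5-carboxylate
Conditions: DDQ (2 equiv), 1,4-dioxane, 100 °C, dark
Reagents that add atoms: none
Why: DDQ dehydrogenation of a chroman to a 2H-chromene (hydride abstraction from benzylic C4 assisted by the ring oxygen ortho to C4a, then loss of the C3 proton), a reaction type known for chromans carrying acyl and ester groups; C2 is quaternary and unaffected, and light is excluded from here on because photochemical ring-opening of 2H-chromenes would scramble C2.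

Step 8
Reactants: 15 methyl (2R)-2-allyl-8-(tert-butyldimethylsilyloxy)-2-methyl-2H-chromene-5-carboxylate
Product: 16 [(2R)-2-allyl-8-(tert-butyldimethylsilyloxy)-2-methyl-2H-chromen-5-yl]methanol
Conditions: iBu2AlH (2.5 equiv), CH2Cl2, −78 °C; Rochelle salt work-up
Reagents that add atoms: none
Why: Reduction of an aryl ester to the benzylic alcohol with excess iBu2AlH at low temperature, conditions under which the aryl silyl ether and both alkenes persist.

Step 9
Reactants: 16 [(2R)-2-allyl-8-(tert-butyldimethylsilyloxy)-2-methyl-2H-chromen-5-yl]methanol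
Product: 17 (2R)-2-allyl-8-(tert-butyldimethylsilyloxy)-2-methyl-2H-chromene-5-carbaldehyde
Conditions: activated MnO2 (15 equiv), CH2Cl2, 20 °C
Reagents that add atoms: none
Why: MnO2 oxidises benzylic alcohols selectively to aldehydes without over-oxidation and leaves alkenes and silyl ethers alone.

Step 10
Reactants: 18 2,4-dihydroxyacetophenone
Product: 19 1-[2,4-bis(tert-butyldimethylsilyloxy)phenyl]ethan-1-one
Conditions: TBSCl (2.5 equiv), imidazole (5 equiv), DMF, 20 → 40 °C
Reagents that add atoms: tert-butyldimethylsilyl chloride, CC(C)(C)[Si](C)(C)Cl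
Why: Standard imidazole-promoted silylation of phenols, with excess reagent and gentle warming to overcome the hydrogen bond of the ortho phenol to the ketone.

Step 11
Reactants: 19 1-[2,4-bis(tert-butyldimethylsilyloxy)phenyl]ethan-1-one; 17 (2R)-2-allyl-8-(tert-butyldimethylsilyloxy)-2-methyl-2H-chromene-5-carbaldehyde
Product: 23 (E)-3-[(2R)-2-allyl-8-(tert-butyldimethylsilyloxy)-2-methyl-2H-chromen-5-yl]-1-[2,4-bis(tert-butyldimethylsilyloxy)phenyl]prop-2-en-1-one, via lithium enolate 20 (not isolated), via lithium aldolate 21 (not isolated), via aldol mesylate 22 (not isolated)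
Conditions: 19 (1.2 equiv), LiN(SiMe3)2 (1.2 equiv), THF, −78 °C; 17, −78 °C; MsCl (1.5 equiv), Et3N (4 equiv), −78 → 20 °C
Reagents that add atoms: none
Why: Directed aldol addition of a preformed lithium enolate to a non-enolisable aryl aldehyde, then mesylation of the aldolate in the same flask and E1cB elimination to the E chalcone, an aldol condensation without hydroxide so that the three aryl silyl ethers survive (the enolate is kept at −78 °C to prevent silyl migration from the ortho oxygen).

Step 12
Reactants: 23 (E)-3-[(2R)-2-allyl-8-(tert-butyldimethylsilyloxy)-2-methyl-2H-chromen-5-yl]-1-[2,4-bis(tert-butyldimethylsilyloxy)phenyl]prop-2-en-1-one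
Product: 24 3-[(2R)-2-allyl-8-(tert-butyldimethylsilyloxy)-2-methyl-2H-chromen-5-yl]-1-[2,4-bis(tert-butyldimethylsilyloxy)phenyl]propan-1-one
Conditions: [(Ph3P)CuH]6 (0.3 equiv), H2O (3 equiv), degassed toluene, 20 °C
Reagents that add atoms: none
Why: Copper hydride conjugate reduction of an enone (hydrocupration to the copper enolate, protonated by water) is selective for the electron-poor C=C, so the styrenyl C3=C4 alkene, the terminal alkene and the ketone should remain.

Step 13
Reactants: 24 3-[(2R)-2-allyl-8-(tert-butyldimethylsilyloxy)-2-methyl-2H-chromen-5-yl]-1-[2,4-bis(tert-butyldimethylsilyloxy)phenyl]propan-1-one; 25 2-methylbut-3-en-2-ol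
Product: 26 1-[2,4-bis(tert-butyldimethylsilyloxy)phenyl]-3-{(2R)-8-(tert-butyldimethylsilyloxy)-2-[(2E)-4-hydroxy-4-methylpent-2-en-1-yl]-2-methyl-2H-chromen-5-yl}propan-1-one
Conditions: 25 (10 equiv), second-generation Hoveyda–Grubbs catalyst (H2IMes)Cl2Ru(=CH-C6H4-2-OiPr) (5 mol %), CH2Cl2, 40 °C, dark
Reagents that add atoms: none
Why: Olefin cross-metathesis of the terminal allyl group with an excess of a tertiary allylic alcohol that homodimerises only slowly, the bulky carbinol end enforcing the E geometry, while the ring C3=C4 alkene next to quaternary C2 is a poor metathesis partner.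

Step 14
Reactants: 26 1-[2,4-bis(tert-butyldimethylsilyloxy)phenyl]-3-{(2R)-8-(tert-butyldimethylsilyloxy)-2-[(2E)-4-hydroxy-4-methylpent-2-en-1-yl]-2-methyl-2H-chromen-5-yl}propan-1-one
Product: 27 1-(2,4-dihydroxyphenyl)-3-{(2R)-8-hydroxy-2-[(2E)-4-hydroxy-4-methylpent-2-en-1-yl]-2-methyl-2H-chromen-5-yl}propan-1-one (target)
Conditions: Bu4NF (3.5 equiv), AcOH (3.5 equiv), THF, 0 °C, dark
Reagents that add atoms: none
Why: Fluoride cleavage of the three aryl silyl ethers, buffered with AcOH so the phenoxides are protonated at once; the acid-free conditions spare the tertiary allylic alcohol and the chromene.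

**Compound list**
1 | methyl 5-oxohexanoate | CC(=O)CCCC(=O)OC | starting material
2 | allylboronic acid pinacol ester | C=CCB1OC(C)(C)C(C)(C)O1 | starting material
3 | methyl (5S)-5-hydroxy-5-methyloct-7-enoate | C=CC[C@@](C)(O)CCCC(=O)OC | intermediate (not isolated)
4 | (6S)-6-allyl-6-methyloxan-2-one | C=CC[C@]1(C)CCCC(=O)O1 | intermediate
5 | (6S)-6-allyl-6-methyloxan-2-ol, anomer mixture | C=CC[C@]1(C)CCCC(O)O1 | intermediate
6 | (6S)-6-allyl-6-methyloxan-2-yl methanesulfonate | C=CC[C@]1(C)CCCC(OS(C)(=O)=O)O1 | intermediate (not isolated)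
7 | (2S)-2-allyl-2-methyl-3,4-dihydro-2H-pyran | C=CC[C@]1(C)CCC=CO1 | intermediate
8 | N-methoxy-N-methylacetamide | CC(=O)N(C)OC | starting material
9 | [(2S)-2-allyl-2-methyl-3,4-dihydro-2H-pyran-6-yl]lithium | C=CC[C@]1(C)CCC=C([Li])O1 | intermediate (not isolated)
10 | 1-[(2S)-2-allyl-2-methyl-3,4-dihydro-2H-pyran-6-yl]ethan-1-one | C=CC[C@]1(C)CCC=C(C(C)=O)O1 | intermediate
11 | tert-butyl({1-[(2S)-2-allyl-2-methyl-3,4-dihydro-2H-pyran-6-yl]ethenyl}oxy)dimethylsilane | C=CC[C@]1(C)CCC=C(C(=C)O[Si](C)(C)C(C)(C)C)O1 | intermediate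
12 | methyl propiolate | C#CC(=O)OC | starting material
13 | methyl (2S)-2-allyl-8-(tert-butyldimethylsilyloxy)-2-methyl-3,4,4a,7-tetrahydro-2H-chromene-5-carboxylate, C4a epimers | C=CC[C@]1(C)CCC2C(C(=O)OC)=CCC(O[Si](C)(C)C(C)(C)C)=C2O1 | intermediate (not isolated)
14 | methyl (2S)-2-allyl-8-(tert-butyldimethylsilyloxy)-2-methylchromane-5-carboxylate | C=CC[C@]1(C)CCc2c(C(=O)OC)ccc(O[Si](C)(C)C(C)(C)C)c2O1 | intermediate
15 | methyl (2R)-2-allyl-8-(tert-butyldimethylsilyloxy)-2-methyl-2H-chromene-5-carboxylate | C=CC[C@]1(C)C=Cc2c(C(=O)OC)ccc(O[Si](C)(C)C(C)(C)C)c2O1 | intermediate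
16 | [(2R)-2-allyl-8-(tert-butyldimethylsilyloxy)-2-methyl-2H-chromen-5-yl]methanol | C=CC[C@]1(C)C=Cc2c(CO)ccc(O[Si](C)(C)C(C)(C)C)c2O1 | intermediate
17 | (2R)-2-allyl-8-(tert-butyldimethylsilyloxy)-2-methyl-2H-chromene-5-carbaldehyde | C=CC[C@]1(C)C=Cc2c(C=O)ccc(O[Si](C)(C)C(C)(C)C)c2O1 | intermediate
18 | 2,4-dihydroxyacetophenone | CC(=O)c1ccc(O)cc1O | starting material
19 | 1-[2,4-bis(tert-butyldimethylsilyloxy)phenyl]ethan-1-one | CC(=O)c1ccc(O[Si](C)(C)C(C)(C)C)cc1O[Si](C)(C)C(C)(C)C | intermediate
20 | lithium enolate of 19 | C=C(O[Li])c1ccc(O[Si](C)(C)C(C)(C)C)cc1O[Si](C)(C)C(C)(C)C | intermediate (not isolated)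
21 | lithium aldolate of 17 and 20, carbinol epimers | C=CC[C@]1(C)C=Cc2c(C(O[Li])CC(=O)c3ccc(O[Si](C)(C)C(C)(C)C)cc3O[Si](C)(C)C(C)(C)C)ccc(O[Si](C)(C)C(C)(C)C)c2O1 | intermediate (not isolated)
22 | β-mesyloxy ketone from 21, epimers | C=CC[C@]1(C)C=Cc2c(C(OS(C)(=O)=O)CC(=O)c3ccc(O[Si](C)(C)C(C)(C)C)cc3O[Si](C)(C)C(C)(C)C)ccc(O[Si](C)(C)C(C)(C)C)c2O1 | intermediate (not isolated)
23 | (E)-3-[(2R)-2-allyl-8-(tert-butyldimethylsilyloxy)-2-methyl-2H-chromen-5-yl]-1-[2,4-bis(tert-butyldimethylsilyloxy)phenyl]prop-2-en-1-one | C=CC[C@]1(C)C=Cc2c(/C=C/C(=O)c3ccc(O[Si](C)(C)C(C)(C)C)cc3O[Si](C)(C)C(C)(C)C)ccc(O[Si](C)(C)C(C)(C)C)c2O1 | intermediate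
24 | 3-[(2R)-2-allyl-8-(tert-butyldimethylsilyloxy)-2-methyl-2H-chromen-5-yl]-1-[2,4-bis(tert-butyldimethylsilyloxy)phenyl]propan-1-one | C=CC[C@]1(C)C=Cc2c(CCC(=O)c3ccc(O[Si](C)(C)C(C)(C)C)cc3O[Si](C)(C)C(C)(C)C)ccc(O[Si](C)(C)C(C)(C)C)c2O1 | intermediate
25 | 2-methylbut-3-en-2-ol | C=CC(C)(C)O | starting material
26 | 1-[2,4-bis(tert-butyldimethylsilyloxy)phenyl]-3-{(2R)-8-(tert-butyldimethylsilyloxy)-2-[(2E)-4-hydroxy-4-methylpent-2-en-1-yl]-2-methyl-2H-chromen-5-yl}propan-1-one | CC(C)(O)/C=C/C[C@]1(C)C=Cc2c(CCC(=O)c3ccc(O[Si](C)(C)C(C)(C)C)cc3O[Si](C)(C)C(C)(C)C)ccc(O[Si](C)(C)C(C)(C)C)c2O1 | intermediate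
27 | 1-(2,4-dihydroxyphenyl)-3-{(2R)-8-hydroxy-2-[(2E)-4-hydroxy-4-methylpent-2-en-1-yl]-2-methyl-2H-chromen-5-yl}propan-1-one | CC(C)(O)/C=C/C[C@]1(C)C=Cc2c(CCC(=O)c3ccc(O)cc3O)ccc(O)c2O1 | target

**Step count**
Total steps: 14. Longest linear sequence: 13 (steps 1–9 and 11–14; step 10 is a one-step branch).

**Steps most likely to fail**

Risk 1, step 6. The ring oxygen O1 may steer the dienophile more strongly than the silyloxy/alkyl pair, so that the ester-bearing carbon bonds to C7 and the regiochemistry is eroded or inverted. The fallback sets out from diene 11 and swaps the dienophile for methyl (E)-3-nitroacrylate, in which the nitro group, not the ester, fixes the orientation. Its ester-bearing carbon is the electrophilic end and therefore bonds to the terminus that the propiolate β-carbon would have taken, here C4a. The cycloaddition in toluene at 20–60 °C should give methyl (2S)-2-allyl-8-(tert-butyldimethylsilyloxy)-2-methyl-6-nitro-3,4,4a,5,6,7-hexahydro-2H-chromene-5-carboxylate F1. DBU then eliminates nitrous acid across C5–C6 to give the same cyclohexadiene 13, and DDQ aromatises it as in the main route, returning at 14.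

Risk 2, step 1. The catalyst may discriminate poorly between the methyl group and the ester-bearing propyl chain, leaving lactone 4 of insufficient enantiomeric purity with no crystalline intermediate to upgrade it. The fallback replaces asymmetric catalysis by a resolution and sets out from 1. Barbier allylation (zinc dust, allyl bromide, THF/aq NH4Cl), selective for the ketone over the ester, gives racemic methyl 5-hydroxy-5-methyloct-7-enoate F2. Acid-catalysed lactonisation gives racemic 6-allyl-6-methyloxan-2-one F3. Aminolysis with (S)-1-phenylethylamine and AlMe3 opens it to two diastereomeric amides, separated by chromatography or crystallisation: (5S)-5-hydroxy-5-methyl-N-[(1S)-1-phenylethyl]oct-7-enamide F4, and (5R)-5-hydroxy-5-methyl-N-[(1S)-1-phenylethyl]oct-7-enamide F5, which is discarded. Warming F4 with aqueous H2SO4 in dioxane re-closes the lactone with release of the amine and returns to the route at 4.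

Risk 3, step 7. Hydride abstraction from C4 may be slow because the C5 ester withdraws electron density from the developing benzylic cation, giving incomplete conversion or decomposition at the temperature required. The fallback sets out from chroman ester 14 and moves the dehydrogenation to a more electron-rich oxidation level. iBu2AlH reduction gives [(2S)-2-allyl-8-(tert-butyldimethylsilyloxy)-2-methylchroman-5-yl]methanol F6. Acetylation (Ac2O, pyridine) gives [(2S)-2-allyl-8-(tert-butyldimethylsilyloxy)-2-methylchroman-5-yl]methyl acetate F7; the acyloxy group disfavours oxidation at the C5 benzylic carbon. DDQ in hot dioxane then gives [(2R)-2-allyl-8-(tert-butyldimethylsilyloxy)-2-methyl-2H-chromen-5-yl]methyl acetate F8. Reductive removal of the acetate with iBu2AlH at −78 °C, which keeps the aryl silyl ether, returns to the route at alcohol 16.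

**Further compounds**
F1 | step 6 | methyl (2S)-2-allyl-8-(tert-butyldimethylsilyloxy)-2-methyl-6-nitro-3,4,4a,5,6,7-hexahydro-2H-chromene-5-carboxylate | C=CC[C@]1(C)CCC2C(C(=O)OC)C([N+](=O)[O-])CC(O[Si](C)(C)C(C)(C)C)=C2O1
F2 | step 1 | racemic methyl 5-hydroxy-5-methyloct-7-enoate | C=CCC(C)(O)CCCC(=O)OC
F3 | step 1 | racemic 6-allyl-6-methyloxan-2-one | C=CCC1(C)CCCC(=O)O1
F4 | step 1 | (5S)-5-hydroxy-5-methyl-N-[(1S)-1-phenylethyl]oct-7-enamide | C=CC[C@@](C)(O)CCCC(=O)N[C@@H](C)c1ccccc1
F5 | step 1 | (5R)-5-hydroxy-5-methyl-N-[(1S)-1-phenylethyl]oct-7-enamide | C=CC[C@](C)(O)CCCC(=O)N[C@@H](C)c1ccccc1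
F6 | step 7 | [(2S)-2-allyl-8-(tert-butyldimethylsilyloxy)-2-methylchroman-5-yl]methanol | C=CC[C@]1(C)CCc2c(CO)ccc(O[Si](C)(C)C(C)(C)C)c2O1
F7 | step 7 | [(2S)-2-allyl-8-(tert-butyldimethylsilyloxy)-2-methylchroman-5-yl]methyl acetate | C=CC[C@]1(C)CCc2c(COC(C)=O)ccc(O[Si](C)(C)C(C)(C)C)c2O1
F8 | step 7 | [(2R)-2-allyl-8-(tert-butyldimethylsilyloxy)-2-methyl-2H-chromen-5-yl]methyl acetate | C=CC[C@]1(C)C=Cc2c(COC(C)=O)ccc(O[Si](C)(C)C(C)(C)C)c2O1
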